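Start from the constants and read them as a count of turnovers: how many monomer units one living end adds before it dies.

| setting | Saturday's | Thursday's |
|---|---|---|
| free monomer | 1.3 M | 1.3 M |
| transfer agent | 0.390 M | 0.390 M |
| initiator | 130 mM | 500 mM |
| time | 8.0 h | 8.0 h |

    living end → dead end A (k1 = 5.6 × 10⁻⁴ /s)
    free monomer + living end → monomer in chains + living end, rate k2*[living end]*[free monomer] (k2 = 0.026 /M/s)
    free monomer + initiator → living end + monomer in chains (k3 = 0.012 /M/s)
    living end + transfer agent → dead chain (k4 = 0.016 /M/s)
    living end + monomer in chains → dead end B (k5 = 0.0012 /M/s)

- which of the two ends with the longer chains by the average number of monomer units in a chain (chains begun, living or dead) ("neither" if they lie within 10%) (Saturday's / Thursday's / neither)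
- average number of monomer units in a chain (chains begun, living or dead) at the end, Saturday's
- average number of monomer units in a chain (chains begun, living or dead) at the end, Thursday's

- the average divides the monomer in chains by the number of chains begun, living and dead together
- run time (Saturday's): 8.0 h

- Define a, the turnover coefficient: the propagation constant 0.026 /M/s over a living end's death rate to dead end A and dead chain, 5.6 × 10⁻⁴ /s plus 0.016 /M/s times the transfer agent charge 0.390 M, with dead end B left aside. That gives a = 3.82 /M, the kinetic chain length per molar of free monomer, so at the charge 1.3 M a chain takes its initiator-step unit plus 4.97 more.
- Keep a ledger: a chain begun at free monomer concentration [M] costs one plus a[M] units. Integrate that with a held, and you have [M] as a function of chains begun.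
- Turn the initiator to Saturday's 130 mM: the ledger leaves 0.688 M of free monomer, so the length is 4.70.
- Turn it to Thursday's 500 mM: the ledger runs dry after 0.467 M of chains, which makes free monomer the limiting reagent by hand, with length 2.78. Trust this less: those chains exceed the transfer agent charge, so holding a at that charge is a rough step.
- Turn the transfer agent down to 0.16 M: a rises to 8.33 /M, so by hand each chain grows longer.
- Turn the time: a living end's half-life at the transfer agent charge is 1.70 min and Saturday's initiator half-life at the ledger's final free monomer is 1.40 min, both far shorter than 8.0 h, so by hand Saturday's length stops moving early.
- The forecast gives 4.7 for Saturday's and 2.5 for Thursday's, picks Saturday's, and says “its chains are clearly shorter”; its Thursday's figure lies below your 2.78.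
- The flasks end at 4.71 for Saturday's and 2.37 for Thursday's, so Saturday's has the longer chains. Thursday's falls below your hand figure, and its dead end B holds 9.25% of the free monomer charged. Now apply a, held, to Saturday's remaining 52% of free monomer: one plus a times that amount is 3.59 units, against 5.97 at the charge, and Saturday's average lies between them.
- Take Saturday's flask with 0.033 M of initiator: the same a leaves 1.11 M of free monomer, which is 85.4% of the charge, at length 5.61. That flask ends with 85.7% of its free monomer charge and a length of 5.62.

(Its constants are assumed; the result is computed.)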